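The trap in this flask is to count catalyst rounds and lose sight of the protic impurity, which stands outside the cycle.

    starting material + free catalyst → catalyst intermediate A (k1 = 200 L mol⁻¹ min⁻¹)
    partner + catalyst intermediate A ⇌ catalyst intermediate B (K2 = 33 L mol⁻¹, k2 = 56 L mol⁻¹ min⁻¹)
    catalyst intermediate B → free catalyst + product (k3 = 41 min⁻¹)
    partner + protic impurity → quenched reagent (k4 = 0.57 L mol⁻¹ min⁻¹)

starting material 0.050 M; partner 0.500 equiv; protic impurity 0.0500 M; free catalyst 0.5 mol%

* the form that holds most of the catalyst when 5.0 % of the starting material are converted (free catalyst / catalyst intermediate A / catalyst intermediate B)
* its share of the catalyst then
* apparent order in partner when 5.0 % of the starting material are converted (percent change of the rate of making product for one percent more partner charged)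
* factor on the rate of making product when 5.0 % of the starting material are converted if free catalyst is charged twice over

The partner is the limiting reagent: its 0.0250 M is less than the 0.050 M of starting material, so I write its balance. Two steps drain it, the quench at k4[protic impurity][partner] and the capture at k2[catalyst intermediate A][partner]. [partner] cancels from their ratio.

Which numbers must be good? The constants k4 and k2, the impurity charge and the catalyst loading each enter that ratio to the first power. If the ratio holds one value throughout, final product is the partner charge over one plus the ratio, so in this reckoning one percent wrong in any of them moves it by 0.671 percent. These four matter.

K2 and k3 matter little: catalyst intermediate B falls back at k2/K2, which is 0.0414 of k3. k1 weighs modestly: with starting material and partner as charged, the wait as free catalyst is 0.140 of the wait as catalyst intermediate A.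

Now the number. 2.04 is my partner tax: partner quenched per partner turned into product, with the impurity as charged and the catalyst wholly as catalyst intermediate A.

Counting the 5.0 % conversion as product, I reckon this flask keeps 0.0174 M of partner then. The waits give catalyst intermediate A 88.8 %. That share times charge over remainder gives an order of 1.27. By the same reckoning, the partner stretches to 0.00824 M of product.

The forecast names catalyst intermediate A at 89 %, with order 1.25 and factor 2.3, holding that “the impurity eats more partner than turnover does”. My order stands above the forecast's.

The run gives catalyst intermediate A at 89.1 %, order 1.2 and factor 2.30. After 12.0 h this flask holds partner 0 %, product 17.2 % and quenched reagent 0.0164 M, a read ratio of 1.91 quenched per product. With free catalyst charged twice over, my tax is 1.02 and I reckon the partner left at that conversion at 0.0200 M against 0.0174 M. Taking the rate as proportional to catalyst and to partner, I get a factor of 2.30; the run's factor is 2.30.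

The constants used here are made up; the flask was simulated.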